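**Strategy.** The route hinges on cutting upper ring C at its oxygen. Without O1 the upper unit is a 3-aryl-indan-1-one, a carbocycle whose one new stereocentre (the future C4) can be installed by catalytic asymmetric aryl addition. The key step, a Baeyer–Villiger oxidation, exploits the position of O1 between aromatic C8a of ring A and C2. In one operation the ring A carbon migrates to oxygen, the C8a–O1 and O1–C2 bonds form, and the five-membered ketone becomes the six-membered lactone with C4 untouched. The precursor is a (3S)-6-benzyloxyindan-1-one carrying hexa-O-benzyl-epigallocatechin at C3 through C8, with bromine capping C6 of the lower ring A.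

Key step: step 9

**Remarks on the chemistry (before the steps)**
- The target is read as (2S,4S)-2,4-cis-4',7-dihydroxyflavan joined from C4 to C8 of (2R,3R)-epigallocatechin. Flavan numbering (O1, C2, C3, C4, C4a, C8a) is used for the upper unit; "lower" marks the epigallocatechin unit. "EGC(Bn)6-8-yl" means (2R,3R)-3,5,7-tris(benzyloxy)-2-[3,4,5-tris(benzyloxy)phenyl]chroman-8-yl.
- The indanone is closed by anionic acylation (step 7), not through an acylium ion. An acylium next to the lower unit would be captured by the flanking benzyloxy oxygen, by the pyran oxygen or by nucleophilic C6 before it reached the position meta to the ring A ether. Ring A therefore enters with an ortho bromine.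
- C6 of the lower ring A, the only free position of the phloroglucinol-type ring, is capped with bromine before the peracid step. The bromine leaves in the final hydrogenolysis.
- The aryl lactone is opened to a Weinreb amide in the flask before ring B is added, because a phenolic ester would release the ketone beside the nucleophile and take up two aryl groups.
- Assumption: the sense of induction of the diene ligand in step 6 is assigned by analogy with simple (E)-cinnamates; if the C3 epimer forms, the (S,S) ligand is used.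
- Assumption: 17 is bought as its THF solution.

**Route**

Step 1
Reactants: 1 (−)-epigallocatechin
Product: 2 hexa-O-benzyl-epigallocatechin
Conditions: BnBr (7 equiv), NaH (6.6 equiv), n-Bu4NI (cat.), DMF, −40 °C to rt, argon
Reagents that add atoms: benzyl bromide, BrCc1ccccc1
Why: Williamson etherification: NaH gives the five phenoxides and then the C3 alkoxide, which are O-benzylated at low temperature faster than ring C-alkylation, and with every phenol capped no quinone-methide pathway can epimerise C2, so the 2R,3R centres are kept.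

Step 2
Reactants: 2 hexa-O-benzyl-epigallocatechin
Product: 3 8-bromo-hexa-O-benzyl-epigallocatechin
Conditions: NBS (1.0 equiv), CH2Cl2, −78 to 0 °C
Reagents that add atoms: N-bromosuccinimide, O=C1CCC(=O)N1Br
Why: Electrophilic aromatic bromination: in 5,7-dialkoxyflavans one equivalent of NBS at low temperature substitutes C8 of ring A in preference to C6 and to the less activated ring B, the known behaviour of benzylated flavan-3-ols.

Step 3
Reactants: 3 8-bromo-hexa-O-benzyl-epigallocatechin; 4 ethyl acrylate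
Product: 5 ethyl (E)-3-[EGC(Bn)6-8-yl]prop-2-enoate
Conditions: Pd2(dba)3 (2.5 mol %), P(t-Bu)3·HBF4 (10 mol %), Cy2NMe (1.5 equiv), dioxane, 80 °C
Reagents that add atoms: none
Why: Mizoroki–Heck reaction: the bulky, electron-rich phosphine lets zerovalent palladium insert into the hindered, electron-rich C8–Br bond, and syn carbopalladation of the acrylate followed by syn β-hydride elimination should give only the E enoate.

Step 4
Reactants: 6 1-benzyloxy-3-bromobenzene
Product: 7 4-benzyloxy-2-bromo-1-iodobenzene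
Conditions: NIS (1.05 equiv), TFA (0.3 equiv), MeCN, rt
Reagents that add atoms: N-iodosuccinimide, O=C1CCC(=O)N1I
Why: Electrophilic aromatic iodination: acid-activated NIS attacks para to the benzyloxy group (ortho to bromine), the most activated position and less hindered than the site between the two substituents.

Step 5
Reactants: 7 4-benzyloxy-2-bromo-1-iodobenzene
Product: 10 (4-benzyloxy-2-bromophenyl)boronic acid, via arylmagnesium chloride 8 (not isolated), via dimethyl boronate 9 (not isolated)
Conditions: i-PrMgCl·LiCl (1.1 equiv), THF, −40 °C; B(OMe)3 (2 equiv), −40 °C to rt; 1 M HCl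
Reagents that add atoms: trimethyl borate, COB(OC)OC; water, O
Why: Iodine–magnesium exchange followed by borylation: the C–I bond exchanges much faster than C–Br, the ortho-bromoarylmagnesium species is stable at −40 °C (no aryne loss), and trapping with trimethyl borate and acidic hydrolysis gives the boronic acid.

Step 6
Reactants: 5 ethyl (E)-3-[EGC(Bn)6-8-yl]prop-2-enoate; 10 (4-benzyloxy-2-bromophenyl)boronic acid
Product: 11 ethyl (3R)-3-(4-benzyloxy-2-bromophenyl)-3-[EGC(Bn)6-8-yl]propanoate
Conditions: [RhCl(C2H4)2]2 (2.5 mol %), (R,R)-Ph-bod* [(1R,4R)-2,5-diphenylbicyclo[2.2.2]octa-2,5-diene] (5.5 mol %), KOH (0.5 equiv), 10 (2.5 equiv), dioxane/H2O (10:1), 50 °C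
Reagents that add atoms: none
Why: Hayashi–Miyaura asymmetric 1,4-addition: transmetalation gives an aryl complex of monovalent rhodium that inserts the enoate and is protonated by water, the C2-symmetric diene choosing the enoate face so that the new diarylmethine centre should form as 3R under catalyst control (the lower-unit stereocentres are remote), while the ortho C–Br bond is inert to monovalent rhodium.

Step 7
Reactants: 11 ethyl (3R)-3-(4-benzyloxy-2-bromophenyl)-3-[EGC(Bn)6-8-yl]propanoate
Product: 13 (3S)-6-benzyloxy-3-[EGC(Bn)6-8-yl]indan-1-one, via aryllithium 12 (not isolated)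
Conditions: t-BuLi (2.1 equiv), THF, −100 to −78 °C; NH4Cl aq
Reagents that add atoms: none
Why: Parham cyclisation: bromine–lithium exchange at −100 °C outruns attack on the ester, the aryllithium acylates itself on the tethered ester (5-exo-trig) and the second equivalent of t-BuLi is consumed by t-BuBr, so the ketone forms without any acylium ion that the oxygens or C6 of the lower ring A could intercept; the diarylmethine centre is not deprotonated and keeps its spatial arrangement (descriptor 3S by priority change).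

Step 8
Reactants: 13 (3S)-6-benzyloxy-3-[EGC(Bn)6-8-yl]indan-1-one
Product: 14 (3S)-6-benzyloxy-3-[6-bromo-EGC(Bn)6-8-yl]indan-1-one
Conditions: NBS (1.05 equiv), CH2Cl2, −78 to −20 °C
Reagents that add atoms: N-bromosuccinimide, O=C1CCC(=O)N1Br
Why: Electrophilic aromatic bromination: C6 of the lower ring A, flanked by two benzyloxy groups, is by far the most nucleophilic position left, so one equivalent of NBS at low temperature should cap it and leave the acyl-deactivated ring A and the ketone α-position alone.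

Step 9
Reactants: 14 (3S)-6-benzyloxy-3-[6-bromo-EGC(Bn)6-8-yl]indan-1-one
Product: 16 (4S)-7-benzyloxy-4-[6-bromo-EGC(Bn)6-8-yl]chroman-2-one, via Criegee adduct 15 (not isolated)
Conditions: mCPBA (3 equiv), TsOH·H2O (0.1 equiv), CH2Cl2, 0–4 °C, dark; Na2S2O3/NaHCO3 aq
Reagents that add atoms: mCPBA, OOC(=O)c1cccc(Cl)c1
Why: Baeyer–Villiger oxidation: the peracid adds to the acid-activated C1 carbonyl to give the Criegee adduct, and the aromatic carbon C7a of ring A migrates to the proximal peroxide oxygen as 3-chlorobenzoate leaves, so oxygen enters between ring A and the carbonyl carbon. The closest known reaction type is the peracid oxidation of 3-aryl-6-alkylindan-1-ones to 4-aryl-3,4-dihydrocoumarins. The six-membered lactone arises by ring expansion through this 1,2-shift (C8a–O1 and O1–C2 formed as the O–O bond breaks), not by cyclisation of a chain. No stereocentre is created, and the diarylmethine carbon (old C3, new C4) is a spectator that keeps its S configuration. Two selectivities are needed: aryl over methylene migration, secured by the higher migratory aptitude of the aromatic carbon over the primary C2 methylene; and ketone over arene oxidation, secured by the bromine at C6 of the lower ring A, which removes the only unsubstituted position of the most electron-rich ring, the other arenes being acyl-deactivated or far less nucleophilic.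

Step 10
Reactants: 16 (4S)-7-benzyloxy-4-[6-bromo-EGC(Bn)6-8-yl]chroman-2-one; 17 4-benzyloxyphenylmagnesium bromide
Product: 19 (3S)-1-(4-benzyloxyphenyl)-3-(4-benzyloxy-2-hydroxyphenyl)-3-[6-bromo-EGC(Bn)6-8-yl]propan-1-one, via Weinreb amide 18 (not isolated)
Conditions: MeNH(OMe)·HCl (1.5 equiv), i-PrMgCl (3.0 equiv), THF, −20 °C; then 17 (3 equiv), 0 °C to rt; NH4Cl aq
Reagents that add atoms: none
Why: Weinreb ketone synthesis run in one flask: the chloromagnesium amide made from the amine salt opens the aryl lactone to the Weinreb amide (phenol as its magnesium salt), and the aryl Grignard then adds once because the five-membered magnesium chelate holds the tetrahedral adduct until work-up, which avoids the double addition expected for a phenolic ester.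

Step 11
Reactants: 19 (3S)-1-(4-benzyloxyphenyl)-3-(4-benzyloxy-2-hydroxyphenyl)-3-[6-bromo-EGC(Bn)6-8-yl]propan-1-one
Product: 21 (2S,4S)-7-benzyloxy-2-(4-benzyloxyphenyl)-4-[6-bromo-EGC(Bn)6-8-yl]chroman, via cyclic hemiketal 20 (not isolated)
Conditions: Et3SiH (5 equiv), BF3·OEt2 (1.5 equiv), CH2Cl2/MeCN (1:1), −40 to −10 °C; NaHCO3 aq
Reagents that add atoms: none
Why: Silane reduction of a cyclic hemiketal (ionic hydrogenation): BF3 ionises the hemiketal formed from the phenol and the ketone to a 2-aryl oxocarbenium ion, and Et3SiH delivers hydride along the axial trajectory anti to the C4 aryl group, so the C2 aryl should end cis to the C4 aryl (new C2 = S, substrate control; also the thermodynamically favoured diequatorial isomer).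

Step 12
Reactants: 21 (2S,4S)-7-benzyloxy-2-(4-benzyloxyphenyl)-4-[6-bromo-EGC(Bn)6-8-yl]chroman
Product: 22 CNP0220331.2 (target)
Conditions: H2 (1 atm), Pd(OH)2/C, Et3N (1.5 equiv), THF/MeOH (1:1), rt; AcOH on work-up, argon
Reagents that add atoms: none
Why: Hydrogenolysis on palladium: all seven benzyl ethers and the aryl C–Br bond are cleaved in one operation (Et3N takes up HBr), while the cyclic benzylic C2–O1 ethers of both units and all four stereocentres should remain untouched.

**Compound list**

1 | (−)-epigallocatechin, (2R,3R) | O[C@@H]1Cc2c(O)cc(O)cc2O[C@@H]1c1cc(O)c(O)c(O)c1 | starting material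
2 | hexa-O-benzyl-epigallocatechin, (2R,3R)-3,5,7-tris(benzyloxy)-2-[3,4,5-tris(benzyloxy)phenyl]chroman | c1c(OCc2ccccc2)cc(OCc2ccccc2)c2c1O[C@H](c1cc(OCc3ccccc3)c(OCc3ccccc3)c(OCc3ccccc3)c1)[C@H](OCc1ccccc1)C2 | intermediate
3 | 8-bromo-hexa-O-benzyl-epigallocatechin | Brc1c(OCc2ccccc2)cc(OCc2ccccc2)c2c1O[C@H](c1cc(OCc3ccccc3)c(OCc3ccccc3)c(OCc3ccccc3)c1)[C@H](OCc1ccccc1)C2 | intermediate
4 | ethyl acrylate | C=CC(=O)OCC | starting material
5 | ethyl (E)-3-[EGC(Bn)6-8-yl]prop-2-enoate | CCOC(=O)/C=C/c1c(OCc2ccccc2)cc(OCc2ccccc2)c2c1O[C@H](c1cc(OCc3ccccc3)c(OCc3ccccc3)c(OCc3ccccc3)c1)[C@H](OCc1ccccc1)C2 | intermediate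
6 | 1-benzyloxy-3-bromobenzene | Brc1cccc(OCc2ccccc2)c1 | starting material
7 | 4-benzyloxy-2-bromo-1-iodobenzene | Ic1ccc(OCc2ccccc2)cc1Br | intermediate
8 | (4-benzyloxy-2-bromophenyl)magnesium chloride | Cl[Mg]c1ccc(OCc2ccccc2)cc1Br | intermediate
9 | dimethyl (4-benzyloxy-2-bromophenyl)boronate | COB(OC)c1ccc(OCc2ccccc2)cc1Br | intermediate
10 | (4-benzyloxy-2-bromophenyl)boronic acid | OB(O)c1ccc(OCc2ccccc2)cc1Br | intermediate
11 | ethyl (3R)-3-(4-benzyloxy-2-bromophenyl)-3-[EGC(Bn)6-8-yl]propanoate | CCOC(=O)C[C@H](c1c(OCc2ccccc2)cc(OCc2ccccc2)c2c1O[C@H](c1cc(OCc3ccccc3)c(OCc3ccccc3)c(OCc3ccccc3)c1)[C@H](OCc1ccccc1)C2)c1ccc(OCc2ccccc2)cc1Br | intermediate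
12 | aryllithium from 11 (Li in place of Br, same spatial arrangement at the methine) | CCOC(=O)C[C@H](c1c(OCc2ccccc2)cc(OCc2ccccc2)c2c1O[C@H](c1cc(OCc3ccccc3)c(OCc3ccccc3)c(OCc3ccccc3)c1)[C@H](OCc1ccccc1)C2)c1ccc(OCc2ccccc2)cc1[Li] | intermediate
13 | (3S)-6-benzyloxy-3-[EGC(Bn)6-8-yl]indan-1-one | O=C1C[C@H](c2c(OCc3ccccc3)cc(OCc3ccccc3)c3c2O[C@H](c2cc(OCc4ccccc4)c(OCc4ccccc4)c(OCc4ccccc4)c2)[C@H](OCc2ccccc2)C3)c2ccc(OCc3ccccc3)cc21 | intermediate
14 | (3S)-6-benzyloxy-3-[6-bromo-EGC(Bn)6-8-yl]indan-1-one (key-step precursor) | O=C1C[C@H](c2c(OCc3ccccc3)c(Br)c(OCc3ccccc3)c3c2O[C@H](c2cc(OCc4ccccc4)c(OCc4ccccc4)c(OCc4ccccc4)c2)[C@H](OCc2ccccc2)C3)c2ccc(OCc3ccccc3)cc21 | intermediate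
15 | Criegee adduct of 14 with mCPBA (C1 hydroxy peroxyester, C1 unassigned) | OC1(OOC(=O)c2cccc(Cl)c2)C[C@H](c2c(OCc3ccccc3)c(Br)c(OCc3ccccc3)c3c2O[C@H](c2cc(OCc4ccccc4)c(OCc4ccccc4)c(OCc4ccccc4)c2)[C@H](OCc2ccccc2)C3)c2ccc(OCc3ccccc3)cc21 | intermediate
16 | (4S)-7-benzyloxy-4-[6-bromo-EGC(Bn)6-8-yl]chroman-2-one (key-step product) | O=C1C[C@H](c2c(OCc3ccccc3)c(Br)c(OCc3ccccc3)c3c2O[C@H](c2cc(OCc4ccccc4)c(OCc4ccccc4)c(OCc4ccccc4)c2)[C@H](OCc2ccccc2)C3)c2ccc(OCc3ccccc3)cc2O1 | intermediate
17 | 4-benzyloxyphenylmagnesium bromide (THF solution) | Br[Mg]c1ccc(OCc2ccccc2)cc1 | starting material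
18 | (3S)-N-methoxy-N-methyl-3-(4-benzyloxy-2-hydroxyphenyl)-3-[6-bromo-EGC(Bn)6-8-yl]propanamide (present as magnesium phenoxide) | CON(C)C(=O)C[C@H](c1c(OCc2ccccc2)c(Br)c(OCc2ccccc2)c2c1O[C@H](c1cc(OCc3ccccc3)c(OCc3ccccc3)c(OCc3ccccc3)c1)[C@H](OCc1ccccc1)C2)c1ccc(OCc2ccccc2)cc1O | intermediate
19 | (3S)-1-(4-benzyloxyphenyl)-3-(4-benzyloxy-2-hydroxyphenyl)-3-[6-bromo-EGC(Bn)6-8-yl]propan-1-one | O=C(C[C@H](c1c(OCc2ccccc2)c(Br)c(OCc2ccccc2)c2c1O[C@H](c1cc(OCc3ccccc3)c(OCc3ccccc3)c(OCc3ccccc3)c1)[C@H](OCc1ccccc1)C2)c1ccc(OCc2ccccc2)cc1O)c1ccc(OCc2ccccc2)cc1 | intermediate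
20 | (4S)-7-benzyloxy-2-(4-benzyloxyphenyl)-4-[6-bromo-EGC(Bn)6-8-yl]chroman-2-ol (cyclic hemiketal, C2 unassigned) | OC1(c2ccc(OCc3ccccc3)cc2)C[C@H](c2c(OCc3ccccc3)c(Br)c(OCc3ccccc3)c3c2O[C@H](c2cc(OCc4ccccc4)c(OCc4ccccc4)c(OCc4ccccc4)c2)[C@H](OCc2ccccc2)C3)c2ccc(OCc3ccccc3)cc2O1 | intermediate
21 | (2S,4S)-7-benzyloxy-2-(4-benzyloxyphenyl)-4-[6-bromo-EGC(Bn)6-8-yl]chroman | c1ccccc1COc1ccc([C@@H]2C[C@H](c3c(OCc4ccccc4)c(Br)c(OCc4ccccc4)c4c3O[C@H](c3cc(OCc5ccccc5)c(OCc5ccccc5)c(OCc5ccccc5)c3)[C@H](OCc3ccccc3)C4)c3ccc(OCc4ccccc4)cc3O2)cc1 | intermediate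
22 | CNP0220331.2, (2S,4S)-4',7-dihydroxyflavan-(4→8)-(2R,3R)-epigallocatechin | Oc1ccc([C@@H]2C[C@H](c3c(O)cc(O)c4c3O[C@H](c3cc(O)c(O)c(O)c3)[C@H](O)C4)c3ccc(O)cc3O2)cc1 | target

**Step count**

Total step count: 12 (ten in the main line, two for the boronic acid 10).
Longest linear sequence: 10 steps (1, 2, 3, 6, 7, 8, 9, 10, 11, 12).

**Steps most likely to fail, riskiest first**

Step 6. Insertion of the arylrhodium species into the hindered, electron-rich enoate may be slow, so that protodeboronation of the ortho-bromo boronic acid consumes the nucleophile, or facial discrimination erodes at the temperature needed. Fallback: replace catalyst control by a covalently bound auxiliary and a stoichiometric organocopper reagent acting on a more electrophilic acceptor. Setting out from 5, saponification (LiOH, THF/H2O) gives (E)-3-[EGC(Bn)6-8-yl]prop-2-enoic acid F1. Mixed-anhydride activation (PivCl, Et3N, THF, −20 °C) and acylation of lithiated (R)-4-phenyloxazolidin-2-one give the N-enoyl imide F2. The arylmagnesium chloride 8 (made from 7 as in step 5) with CuBr·SMe2 in THF/SMe2 at −40 °C should add anti to the 4-phenyl group of the magnesium-chelated syn-s-cis imide to give the conjugate adduct F3. Bromomagnesium ethoxide (EtMgBr added to EtOH, THF, 0 °C) transesterifies the imide and returns to the route at 11.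

Step 9. The peracid may oxidise the alkoxy-rich arenes faster than it adds to the hindered, conjugated ketone; the acid co-catalyst may also ionise the lower C2–O1 bond. Fallback: make the C8a–O1 bond by C–O cross-coupling in place of oxygen insertion. Setting out from 11, palladium-catalysed hydroxylation of the aryl bromide (Pd2(dba)3, t-BuXPhos, KOH, dioxane/H2O, 100 °C) converts C–Br into the phenoxide and saponifies the ester. Acidification (1 M HCl, then TsOH cat., toluene, 40 °C) closes the hydroxy acid to (4S)-7-benzyloxy-4-[EGC(Bn)6-8-yl]chroman-2-one F4. NBS (CH2Cl2, −78 °C) then brominates C6 of the lower ring A and returns to the route at 16.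

Step 11. The newly formed 4-alkoxybenzylic C2–O1 bond may re-ionise under BF3 and take a second hydride (ring-opening over-reduction), or hydride delivery may be incompletely face-selective. Fallback: set C2 by reagent-controlled ketone reduction and close the ring by SN2 etherification. Setting out from 19, Corey–Bakshi–Shibata reduction ((S)-2-methyl-CBS-oxazaborolidine, BH3·SMe2, THF, −20 °C) should give the (1R)-configured benzylic alcohol F5. Mitsunobu cyclisation (PPh3, DIAD, THF, 0 °C) engages the phenol with inversion at the carbinol carbon and returns to the route at 21.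

**Further compounds**

F1 | step 6 | (E)-3-[EGC(Bn)6-8-yl]prop-2-enoic acid | OC(=O)/C=C/c1c(OCc2ccccc2)cc(OCc2ccccc2)c2c1O[C@H](c1cc(OCc3ccccc3)c(OCc3ccccc3)c(OCc3ccccc3)c1)[C@H](OCc1ccccc1)C2
F2 | step 6 | (4R)-3-{(E)-3-[EGC(Bn)6-8-yl]prop-2-enoyl}-4-phenyloxazolidin-2-one | O=C(/C=C/c1c(OCc2ccccc2)cc(OCc2ccccc2)c2c1O[C@H](c1cc(OCc3ccccc3)c(OCc3ccccc3)c(OCc3ccccc3)c1)[C@H](OCc1ccccc1)C2)N1[C@H](c2ccccc2)COC1=O
F3 | step 6 | (4R)-3-{(3R)-3-(4-benzyloxy-2-bromophenyl)-3-[EGC(Bn)6-8-yl]propanoyl}-4-phenyloxazolidin-2-one | O=C(C[C@H](c1c(OCc2ccccc2)cc(OCc2ccccc2)c2c1O[C@H](c1cc(OCc3ccccc3)c(OCc3ccccc3)c(OCc3ccccc3)c1)[C@H](OCc1ccccc1)C2)c1ccc(OCc2ccccc2)cc1Br)N1[C@H](c2ccccc2)COC1=O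
F4 | step 9 | (4S)-7-benzyloxy-4-[EGC(Bn)6-8-yl]chroman-2-one | O=C1C[C@H](c2c(OCc3ccccc3)cc(OCc3ccccc3)c3c2O[C@H](c2cc(OCc4ccccc4)c(OCc4ccccc4)c(OCc4ccccc4)c2)[C@H](OCc2ccccc2)C3)c2ccc(OCc3ccccc3)cc2O1
F5 | step 11 | (1R,3S)-1-(4-benzyloxyphenyl)-3-(4-benzyloxy-2-hydroxyphenyl)-3-[6-bromo-EGC(Bn)6-8-yl]propan-1-ol | c1ccccc1COc1ccc([C@H](O)C[C@H](c2c(OCc3ccccc3)c(Br)c(OCc3ccccc3)c3c2O[C@H](c2cc(OCc4ccccc4)c(OCc4ccccc4)c(OCc4ccccc4)c2)[C@H](OCc2ccccc2)C3)c2ccc(OCc3ccccc3)cc2O)cc1
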